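The vessel is closed, stirred and of constant volume, so any charged electrophile that reads as neither electrophile nor target has gone on to something unseen, and we take it to have passed through the target.

| flask | electrophile | nucleophile | remark | time |
|---|---|---|---|---|
| autumn | 0.037 M | 0.055 M | run made earlier |  |
| winter | 0.15 M | 0.055 M | run made earlier |  |
| dawn | 0.33 M | 0.055 M | run made earlier |  |
| green | 0.050 M | 0.0550 M |  | 6.0 min |
| teal | 0.10 M | 0.0550 M |  | 6.0 min |
| violet | 0.20 M | 0.0550 M |  | 6.0 min |
| red | 0.40 M | 0.0550 M |  | 6.0 min |

| run | time / min | target / % | electrophile / % |
|---|---|---|---|
| autumn | 0.833 | 18.5 | 79.1 |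
| autumn | 1.50 | 27.0 | 68.3 |
| autumn | 2.50 | 32.5 | 58.1 |
| autumn | 3.00 | 35.5 | 54.2 |
| autumn | 4.00 | 35.2 | 48.1 |
| winter | 0.833 | 12.8 | 86.6 |
| winter | 1.50 | 15.0 | 82.9 |
| winter | 2.50 | 14.8 | 80.7 |
| winter | 3.00 | 14.2 | 80.7 |
| winter | 4.00 | 13.1 | 78.4 |
| dawn | 0.333 | 4.4 | 93.2 |
| dawn | 0.667 | 7.5 | 92.0 |
| dawn | 1.33 | 9.1 | 90.8 |
| dawn | 2.00 | 7.1 | 90.5 |
| dawn | 4.00 | 6.7 | 89.5 |

(standard deviation of a reading: 0.5 percentage points)

- "hardly changes" means that all values lie within two and a half points (for a concentration: within two and a half percent of the largest)

* [target] at the end for green, teal, violet, red, in this order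
* how the row runs (falls all the way / rises all the way / hardly changes / falls, then rises / rises, then falls)

How fast does target go? In the autumn run that unseen fraction of the charge grows by 12 percentage points between 1.50 min and 4.00 min, while target averages 31.1%. So we read 0.154 /min as the loss constant, the share of the target lost per minute (a first-order rate constant).

Does making keep up with that loss? We take making as the fall of electrophile and loss as the constant times target. Late in each run their ratio reads 1.28 in autumn, 0.712 in winter and 0.470 in dawn, though dawn's rests on a small fall. Target grows while this ratio stands above one and shrinks while it stands below one, so the autumn readings stand near their peak and the winter and dawn readings stand past theirs, with the dawn ratio lower than the winter ratio.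

What stands at 6.0 min? The last two autumn readings of target differ by 0.3 points against a scatter of 0.5 points, so we hold that run level at 0.0130 M. Letting the net loss run on from 4.00 min, we estimate 0.0180 M for winter and 0.0188 M for dawn. Green's charge of electrophile lies above autumn's and red's above dawn's, so we commit to a row that climbs from above the first figure to above the last.

The forecast, whose figures are its own and not ours, gave 0.0145 M, 0.017 M, 0.0185 M and 0.0195 M, rises all the way, holding that “The order from the 4 min values should survive”.

The flasks give 0.0135 M, 0.0156 M, 0.0173 M and 0.0193 M: rises all the way.

    target → over-reaction product (k = 0.00260 /s)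
    electrophile + nucleophile → acid set free + target (k = 0.100 /M/s)
    nucleophile + acid set free ⇌ protonated nucleophile, settled at all times (K = 910 /M)

In green, with each step taken net, target is made 3.74 times as fast as it is used up at 1.21 min but 0.507 times as fast at 6.00 min, when the loss constant puts the loss at 0.0414 /min of the charge on 26.9% of target. In red, the same constant on the mean target between 3.00 min and 6.00 min gives 2.58% of the charge, and the over-reaction product goes from 2.92% to 5.53%.

All runs are calculated for substances that don't exist, and the scatter is random.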